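The cyclohexanone ring (C1, C2, C3, C4, C4a, C9b of the hexahydrodibenzofuranone core) is closed last, at C2–C3. The precursor is a 3,3-disubstituted 2,3-dihydrobenzofuran-2-ol (lactol) that carries an enoate arm and a propanoate arm on the future C9b. Base opens the lactol, the freed phenoxide adds to the enoate and sets the O5–C4a bond, and the propanoate enolate (C2) acylates the acetate carbonyl (C3) in a Dieckmann condensation. One operation thus builds the dihydrofuran and cyclohexanone rings, the C4a stereocenter and the C9b formyl group. It exploits the β-aryloxy ketone unit O5–C4a–C4–C3 and the quaternary C9b. A Z-selective Horner–Wadsworth–Emmons olefination and a macrocyclic Suzuki coupling then attach the spermidine bridge.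

Key step: step 4

Remark on numbering: core atoms carry dibenzo[b,d]furan numbers (C1–C4, C4a, O5, C5a, C6–C9, C9a, C9b; ketone at C3, quaternary carbon C9b, aryl substituent at C8); the target is (4aR,9bS). Spermidine nitrogens are N1 (propyl end), N4 (central) and N8 (butyl end).

Remark on assumptions: 1, 14 and 15 are taken as catalogue compounds, and the antipode of the ammonium catalyst in step 2 that leads to (R)-5 is assumed to be identified in a test run.

Step 1
Reactants: 1 5-bromobenzofuran-2(3H)-one; 2 tert-butyl acrylate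
Product: 3 tert-butyl 3-(5-bromo-2-oxo-2,3-dihydro-1-benzofuran-3-yl)propanoate (racemic)
Conditions: 1 (2 equiv), 2 (1 equiv, slow addition), DBU (10 mol %), MeCN, 0 °C
Reagents that add atoms: none
Why: Michael addition of the aromatic-stabilized lactone enolate to the acrylate, in which excess 1 and slow addition should hold back double alkylation; the C3 stereocenter is racemic here and is set anew in step 2.

Step 2
Reactants: 3 tert-butyl 3-(5-bromo-2-oxo-2,3-dihydro-1-benzofuran-3-yl)propanoate; 4 methyl propiolate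
Product: 5 methyl (2E)-3-[(3R)-5-bromo-3-(3-tert-butoxy-3-oxopropyl)-2-oxo-2,3-dihydro-1-benzofuran-3-yl]prop-2-enoate
Conditions: 4,4-dibutyl-2,6-bis(3,4,5-trifluorophenyl)-4,5-dihydro-3H-dinaphtho[2,1-c:1',2'-e]azepinium bromide (single antipode, 2 mol %), K2CO3 (solid), toluene, −40 °C
Reagents that add atoms: none
Why: Asymmetric phase-transfer conjugate addition of a tertiary lactone enolate to an acetylenic ester, in which the chiral ammonium cation should shield one face of the planar enolate and so set the quaternary carbon (future C9b); the geometry of the new enoate is of no consequence because this double bond is consumed in step 4.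

Step 3
Reactants: 5 methyl (2E)-3-[(3R)-5-bromo-3-(3-tert-butoxy-3-oxopropyl)-2-oxo-2,3-dihydro-1-benzofuran-3-yl]prop-2-enoate
Product: 6 methyl (2E)-3-[(3R)-5-bromo-3-(3-tert-butoxy-3-oxopropyl)-2-hydroxy-2,3-dihydro-1-benzofuran-3-yl]prop-2-enoate (lactol, both C2 anomers)
Conditions: LiAlH(OtBu)3 (1.3 equiv), THF, −30 to 0 °C; aq. potassium sodium tartrate
Reagents that add atoms: none
Why: Partial reduction of an aryl ester, in which the hindered alkoxyaluminium hydride should attack only the strained aryl lactone carbonyl, leave the methyl enoate and the tert-butyl ester untouched and stop at the cyclic hemiacetal aluminate; C3 is not affected.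

Step 4
Reactants: 6 methyl (2E)-3-[(3R)-5-bromo-3-(3-tert-butoxy-3-oxopropyl)-2-hydroxy-2,3-dihydro-1-benzofuran-3-yl]prop-2-enoate
Product: 10 (4aR,9bS)-8-bromo-3-oxo-1,2,3,4,4a,9b-hexahydrodibenzo[b,d]furan-9b-carbaldehyde, via oxa-Michael adduct 7 (not isolated), via β-keto ester 8 (not isolated), via β-keto acid 9 (not isolated)
Conditions: DBU (0.2 equiv), THF, 23 °C; KOtBu (2.5 equiv), 0 to 23 °C; then TFA/CH2Cl2 (1:3), 23 °C; then toluene, 70 °C
Reagents that add atoms: none
Why: DBU should open the lactol to the phenol–aldehyde, whose phenoxide adds 5-exo-trig to the enoate (reversible oxa-Michael addition) to give 7, which moves the oxygen from the lactol carbon to the future C4a and unmasks the C9b formyl group; KOtBu then forms the tert-butyl ester enolate at the future C2, which attacks the methyl ester carbonyl (future C3) in a 6-exo-trig Dieckmann condensation that is driven by deprotonation of β-keto ester 8. The closest known reaction types are the Dieckmann condensation of pimelates and the base-induced lactol opening with oxa-Michael ring switch. The only new stereocenter, C4a, is controlled by C9b, because only the 2,3-cis epimer of 7 can reach the cis-fused transition state and the trans epimer is recycled by retro-oxa-Michael reaction and re-addition. The step needs C2 and not C4 as the nucleophile and the esters and not the aldehyde as reaction partners: the tert-butyl ester is a poor acyl acceptor, an enolate at C4 expels the C4a aryloxide instead of being acylated, and every aldol reaction onto the C9b aldehyde would have to close a four-membered ring. Acidolysis of the tert-butyl ester and loss of CO2 from β-keto acid 9 should then leave ketone 10.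

Step 5
Reactants: 10 (4aR,9bS)-8-bromo-3-oxo-1,2,3,4,4a,9b-hexahydrodibenzo[b,d]furan-9b-carbaldehyde
Product: 11 (4aR,9bS)-3-oxo-8-(4,4,5,5-tetramethyl-1,3,2-dioxaborolan-2-yl)-1,2,3,4,4a,9b-hexahydrodibenzo[b,d]furan-9b-carbaldehyde
Conditions: B2pin2 (1.2 equiv), Pd(dppf)Cl2 (5 mol %), KOAc (3 equiv), 1,4-dioxane, 85 °C
Reagents that add atoms: bis(pinacolato)diboron, CC1(C)OB(OC1(C)C)B1OC(C)(C)C(C)(C)O1
Why: Miyaura borylation of the aryl bromide, in which the weak base KOAc should not enolize the β-aryloxy ketone and both carbonyl groups are tolerated.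

Step 6
Reactants: 12 spermidine
Product: 13 4-(1,3-diazinan-1-yl)butan-1-amine [1-(4-aminobutyl)hexahydropyrimidine]
Conditions: aq. CH2O (37 %, 1.0 equiv), H2O, 0 to 23 °C
Reagents that add atoms: formaldehyde, C=O
Why: Aminal formation between the 1,3-related N1 and N4 closes a six-membered ring, which should leave the primary amine N8 as the most reactive nitrogen and so differentiates the two ends of the triamine.

Step 7
Reactants: 13 4-(1,3-diazinan-1-yl)butan-1-amine; 14 (2Z)-3-iodoprop-2-enoic acid; 15 (diphenoxyphosphoryl)acetic acid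
Product: 17 diphenyl [2-(3-{4-[(2Z)-3-iodoprop-2-enamido]butyl}-1,3-diazinan-1-yl)-2-oxoethyl]phosphonate, via N8-monoamide 16 (not isolated)
Conditions: 14 (1.0 equiv), DIC, HOBt, CH2Cl2, −15 °C; then 15 (1.1 equiv), DIC, 0 to 23 °C
Reagents that add atoms: none
Why: Two carbodiimide amide couplings in one flask, in which the primary amine N8 should be acylated first and the ring N–H (N1) second; no base is present, so the Z-iodoalkene should keep its geometry, and the second acylation follows at once so that the free ring amine does not attack the iodoacrylamide.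

Step 8
Reactants: 11 (4aR,9bS)-3-oxo-8-(4,4,5,5-tetramethyl-1,3,2-dioxaborolan-2-yl)-1,2,3,4,4a,9b-hexahydrodibenzo[b,d]furan-9b-carbaldehyde; 17 diphenyl [2-(3-{4-[(2Z)-3-iodoprop-2-enamido]butyl}-1,3-diazinan-1-yl)-2-oxoethyl]phosphonate
Product: 18 (4aR,9bS)-9b-[(1Z)-3-(3-{4-[(2Z)-3-iodoprop-2-enamido]butyl}-1,3-diazinan-1-yl)-3-oxoprop-1-en-1-yl]-8-(4,4,5,5-tetramethyl-1,3,2-dioxaborolan-2-yl)-1,2,4,4a-tetrahydrodibenzo[b,d]furan-3(9bH)-one
Conditions: 17, NaH (1.0 equiv), THF, 0 °C; then 11, −78 to −20 °C
Reagents that add atoms: none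
Why: Z-selective Horner–Wadsworth–Emmons olefination with a diaryl phosphonoacetamide, in which the electron-poor phenoxy groups should make elimination from the kinetically favoured adduct fast and so give the Z-acrylamide; the non-enolizable C9b aldehyde is the only electrophile that should react, since the stabilized anion does not enolize the ketone and the vinyl iodide and boronate are inert at low temperature.

Step 9
Reactants: 18 (4aR,9bS)-9b-[(1Z)-3-(3-{4-[(2Z)-3-iodoprop-2-enamido]butyl}-1,3-diazinan-1-yl)-3-oxoprop-1-en-1-yl]-8-(4,4,5,5-tetramethyl-1,3,2-dioxaborolan-2-yl)-1,2,4,4a-tetrahydrodibenzo[b,d]furan-3(9bH)-one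
Product: 19 the N1,N4-methylene-bridged macrocycle (target skeleton in which a CH2 group joins the C9b-side amide nitrogen and the central amine as a 1,3-diazinane ring)
Conditions: Pd(PPh3)4 (10 mol %), K3PO4 (3 equiv), THF/H2O (10:1), 45 °C, 1 mM (slow addition of 18)
Reagents that add atoms: none
Why: Intramolecular Suzuki–Miyaura coupling of the aryl boronate with the (Z)-vinyl iodide under high dilution, which proceeds with retention at the alkene and should therefore give the Z-cinnamamide while it closes the twenty-membered ring at an unhindered sp2–sp2 bond.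

Step 10
Reactants: 19 the N1,N4-methylene-bridged macrocycle
Product: 20 CNP0159470.1, the (4aR,9bS)-3-oxo-1,2,3,4,4a,9b-hexahydrodibenzo[b,d]furan bridged from C9b to C8 by the chain (Z)-CH=CH–CO–NH–(CH2)3–NH–(CH2)4–NH–CO–CH=CH-(Z)
Conditions: malonic acid (5 equiv), pyridine, EtOH, 70 °C; aq. NaHCO3 work-up
Reagents that add atoms: none
Why: Removal of the methylene bridge by Knoevenagel-type transfer of the aminal carbon to malonic acid under buffered conditions, which should free the secondary amide N–H and the central secondary amine without touching the ketone, the aryl ether or the two Z double bonds.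

Compound list
1 | 5-bromobenzofuran-2(3H)-one | O=C1Cc2cc(Br)ccc2O1 | starting material
2 | tert-butyl acrylate | C=CC(=O)OC(C)(C)C | starting material
3 | tert-butyl 3-(5-bromo-2-oxo-2,3-dihydro-1-benzofuran-3-yl)propanoate (racemic) | O=C1Oc2ccc(Br)cc2C1CCC(=O)OC(C)(C)C | intermediate
4 | methyl propiolate | C#CC(=O)OC | starting material
5 | methyl (2E)-3-[(3R)-5-bromo-3-(3-tert-butoxy-3-oxopropyl)-2-oxo-2,3-dihydro-1-benzofuran-3-yl]prop-2-enoate | CC(C)(C)OC(=O)CC[C@@]1(/C=C/C(=O)OC)c2cc(Br)ccc2OC1=O | intermediate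
6 | methyl (2E)-3-[(3R)-5-bromo-3-(3-tert-butoxy-3-oxopropyl)-2-hydroxy-2,3-dihydro-1-benzofuran-3-yl]prop-2-enoate (lactol, both C2 anomers) | CC(C)(C)OC(=O)CC[C@@]1(/C=C/C(=O)OC)c2cc(Br)ccc2OC1O | intermediate
7 | tert-butyl 3-[(2R,3S)-5-bromo-3-formyl-2-(2-methoxy-2-oxoethyl)-2,3-dihydro-1-benzofuran-3-yl]propanoate (the epimer that cyclizes; in equilibrium with its C2 epimer) | CC(C)(C)OC(=O)CC[C@]1(C=O)c2cc(Br)ccc2O[C@@H]1CC(=O)OC | intermediate
8 | tert-butyl (4aR,9bS)-8-bromo-9b-formyl-3-oxo-1,2,3,4,4a,9b-hexahydrodibenzo[b,d]furan-2-carboxylate (C2 epimers and enol) | O=C1C(C(=O)OC(C)(C)C)C[C@]2(C=O)c3cc(Br)ccc3O[C@@H]2C1 | intermediate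
9 | (4aR,9bS)-8-bromo-9b-formyl-3-oxo-1,2,3,4,4a,9b-hexahydrodibenzo[b,d]furan-2-carboxylic acid | O=C1C(C(=O)O)C[C@]2(C=O)c3cc(Br)ccc3O[C@@H]2C1 | intermediate
10 | (4aR,9bS)-8-bromo-3-oxo-1,2,3,4,4a,9b-hexahydrodibenzo[b,d]furan-9b-carbaldehyde | O=C1CC[C@]2(C=O)c3cc(Br)ccc3O[C@@H]2C1 | intermediate
11 | (4aR,9bS)-3-oxo-8-(4,4,5,5-tetramethyl-1,3,2-dioxaborolan-2-yl)-1,2,3,4,4a,9b-hexahydrodibenzo[b,d]furan-9b-carbaldehyde | O=C1CC[C@]2(C=O)c3cc(B4OC(C)(C)C(C)(C)O4)ccc3O[C@@H]2C1 | intermediate
12 | spermidine | NCCCNCCCCN | starting material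
13 | 4-(1,3-diazinan-1-yl)butan-1-amine | NCCCCN1CCCNC1 | intermediate
14 | (2Z)-3-iodoprop-2-enoic acid | OC(=O)/C=C\I | starting material
15 | (diphenoxyphosphoryl)acetic acid | OC(=O)CP(=O)(Oc1ccccc1)Oc1ccccc1 | starting material
16 | (2Z)-N-[4-(1,3-diazinan-1-yl)butyl]-3-iodoprop-2-enamide | O=C(/C=C\I)NCCCCN1CCCNC1 | intermediate
17 | diphenyl [2-(3-{4-[(2Z)-3-iodoprop-2-enamido]butyl}-1,3-diazinan-1-yl)-2-oxoethyl]phosphonate | O=C(/C=C\I)NCCCCN1CCCN(C1)C(=O)CP(=O)(Oc1ccccc1)Oc1ccccc1 | intermediate
18 | (4aR,9bS)-9b-[(1Z)-3-(3-{4-[(2Z)-3-iodoprop-2-enamido]butyl}-1,3-diazinan-1-yl)-3-oxoprop-1-en-1-yl]-8-(4,4,5,5-tetramethyl-1,3,2-dioxaborolan-2-yl)-1,2,4,4a-tetrahydrodibenzo[b,d]furan-3(9bH)-one | O=C1CC[C@]2(/C=C\C(=O)N4CCCN(CCCCNC(=O)/C=C\I)C4)c3cc(B5OC(C)(C)C(C)(C)O5)ccc3O[C@@H]2C1 | intermediate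
19 | N1,N4-methylene-bridged macrocycle (target skeleton with a CH2 group between the C9b-side amide nitrogen and the central amine) | O=C1CC[C@]23/C=C\C(=O)N5CCCN(C5)CCCCNC(=O)/C=C\c4ccc(c2c4)O[C@@H]3C1 | intermediate
20 | CNP0159470.1 | O=C1CC[C@]23/C=C\C(=O)NCCCNCCCCNC(=O)/C=C\c4ccc(c2c4)O[C@@H]3C1 | target

Total step count: 10 (steps 1–5 core, steps 6–7 linker, steps 8–10 end game).
Longest linear sequence: 8 steps (1, 2, 3, 4, 5, 8, 9, 10).

Steps most likely to fail

Step 4. What may go wrong is loss of the formyl group by alkoxide-induced C–C cleavage or aldehyde disproportionation while the ring-opened phenoxide–aldehyde is present, or stalling at the oxa-Michael stage. The fallback sets out from 6 and comes back at 10. Lactol 6 would be isomerized with catalytic DBU alone and the oxa-Michael adduct 7 isolated. Its aldehyde would be masked with HC(OMe)3 and PPTS in MeOH as tert-butyl 3-[(3S)-5-bromo-3-(dimethoxymethyl)-2-(2-methoxy-2-oxoethyl)-2,3-dihydro-1-benzofuran-3-yl]propanoate F1. A separate Dieckmann condensation (KOtBu, THF, 0 to 40 °C) should then give tert-butyl (4aR,9bS)-8-bromo-9b-(dimethoxymethyl)-3-oxo-1,2,3,4,4a,9b-hexahydrodibenzo[b,d]furan-2-carboxylate F2. Aqueous TFA followed by warming should remove the acetal, the tert-butyl group and CO2 and deliver 10.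

Step 2. What may go wrong is poor facial selectivity, or a background addition outside the chiral ion pair that erodes the enantiomeric purity. The fallback sets out from 3 and comes back at 5. The addition to 4 would be run without a chiral catalyst (DABCO, 10 mol %, MeCN, 23 °C) to give racemic methyl (2E)-3-[5-bromo-3-(3-tert-butoxy-3-oxopropyl)-2-oxo-2,3-dihydro-1-benzofuran-3-yl]prop-2-enoate F3. F3 would be resolved by preparative chromatography on a chiral stationary phase, and the (R)-enantiomer is 5.

Step 9. What may go wrong is oligomerization in competition with ring closure, and Z-to-E isomerization of the iodoacrylamide or protodeboronation during a slow macrocyclic coupling under aqueous base. The fallback sets out from 10 and 17 and comes back at 19; it replaces the Suzuki coupling by a base-free Stille ring closure and needs no borylation. Linker 17 would be stannylated with (Bu3Sn)2 and Pd(PPh3)4 in toluene at 60 °C to diphenyl [2-oxo-2-(3-{4-[(2Z)-3-(tributylstannyl)prop-2-enamido]butyl}-1,3-diazinan-1-yl)ethyl]phosphonate F4. Olefination of bromo aldehyde 10 with F4 under the conditions of step 8 should give (4aR,9bS)-8-bromo-9b-[(1Z)-3-oxo-3-(3-{4-[(2Z)-3-(tributylstannyl)prop-2-enamido]butyl}-1,3-diazinan-1-yl)prop-1-en-1-yl]-1,2,4,4a-tetrahydrodibenzo[b,d]furan-3(9bH)-one F5. Macrocyclic Stille coupling of F5 (Pd2(dba)3, P(tBu)3, 1,4-dioxane, 60 °C, 1 mM) should then close the ring to 19.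

Further compounds
F1 | step 4 | tert-butyl 3-[(3S)-5-bromo-3-(dimethoxymethyl)-2-(2-methoxy-2-oxoethyl)-2,3-dihydro-1-benzofuran-3-yl]propanoate (C2 epimers) | CC(C)(C)OC(=O)CC[C@]1(C(OC)OC)c2cc(Br)ccc2OC1CC(=O)OC
F2 | step 4 | tert-butyl (4aR,9bS)-8-bromo-9b-(dimethoxymethyl)-3-oxo-1,2,3,4,4a,9b-hexahydrodibenzo[b,d]furan-2-carboxylate | O=C1C(C(=O)OC(C)(C)C)C[C@]2(C(OC)OC)c3cc(Br)ccc3O[C@@H]2C1
F3 | step 2 | methyl (2E)-3-[5-bromo-3-(3-tert-butoxy-3-oxopropyl)-2-oxo-2,3-dihydro-1-benzofuran-3-yl]prop-2-enoate (racemic) | CC(C)(C)OC(=O)CCC1(/C=C/C(=O)OC)c2cc(Br)ccc2OC1=O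
F4 | step 9 | diphenyl [2-oxo-2-(3-{4-[(2Z)-3-(tributylstannyl)prop-2-enamido]butyl}-1,3-diazinan-1-yl)ethyl]phosphonate | CCCC[Sn](CCCC)(CCCC)/C=C\C(=O)NCCCCN1CCCN(C1)C(=O)CP(=O)(Oc1ccccc1)Oc1ccccc1
F5 | step 9 | (4aR,9bS)-8-bromo-9b-[(1Z)-3-oxo-3-(3-{4-[(2Z)-3-(tributylstannyl)prop-2-enamido]butyl}-1,3-diazinan-1-yl)prop-1-en-1-yl]-1,2,4,4a-tetrahydrodibenzo[b,d]furan-3(9bH)-one | O=C1CC[C@]2(/C=C\C(=O)N4CCCN(CCCCNC(=O)/C=C\[Sn](CCCC)(CCCC)CCCC)C4)c3cc(Br)ccc3O[C@@H]2C1
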